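I began with one ratio. The flasks below were to be ranked by target at 6.0 h, and the earlier runs were what I had to go on.

| setting | ash | maple | alder | north | north-west | east | south | north-east |
|---|---|---|---|---|---|---|---|---|
| substrate | 0.041 M | 0.061 M | 0.050 M | 0.050 M | 0.050 M | 0.050 M | 0.080 M | 0.050 M |
| reagent | 1 equiv | 1 equiv | 0.91 equiv | 0.250 equiv | 3.00 equiv | 4.00 equiv | 1.00 equiv | 1.00 equiv |
| free catalyst | 15 mol% | 15 mol% | 15 mol% | 15 mol% | 15 mol% | 15 mol% | 15 mol% | 15 mol% |
| remark | run made earlier | run made earlier | run made earlier |  |  |  |  |  |
| time |  |  |  | 6.0 h | 6.0 h | 6.0 h | 6.0 h | 6.0 h |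

| run | time / h | target / % | substrate / % |
|---|---|---|---|
| ash | 1.00 | 8.2 | 85.3 |
| ash | 2.00 | 15.5 | 75.3 |
| ash | 3.00 | 21.0 | 67.8 |
| ash | 4.00 | 24.0 | 60.9 |
| maple | 0.333 | 5.3 | 93.9 |
| maple | 0.833 | 10.4 | 82.6 |
| maple | 2.00 | 21.2 | 67.6 |
| maple | 4.00 | 29.7 | 52.3 |
| alder | 0.500 | 4.8 | 92.5 |
| alder | 1.33 | 12.0 | 80.9 |
| alder | 2.50 | 19.5 | 69.6 |
| alder | 4.00 | 25.0 | 59.9 |

(readings scatter by 0.5 percentage points)

1. ranking by amount of target, in percent of the substrate charged, from high to low, at 6.0 h (north / north-west / east / south / north-east)
2. the amount of target, in percent of the substrate charged of the flask you put first, at 6.0 h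
3. the amount of target, in percent of the substrate charged of the flask you put last, at 6.0 h



Pooling the last readings of the runs, I took target formed per substrate lost, the selectivity, as a reading of 0.620. Run by run it read 0.614 in ash, 0.623 in maple and 0.623 in alder, so I reckoned each flask as this ratio times its substrate lost.

I turned the reagent first. Assuming one reagent per substrate lost, I took reagent as the limiting reagent in north at 0.250 equiv, and by my ratio that put a ceiling of 15.5% on target there. For east and north-west, charged with reagent in excess, I put the ceiling at 62.0%, and I expected east, with 4.00 equiv against 3.00 equiv, to come nearer to it.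

Then I turned the substrate concentration. By hand, I expected south, at 0.080 M against 0.050 M in north-east and at equal equivalents, to run ahead, and at 4.00 h maple's 29.7% stood above ash's 24.0%, so I put south above north-east.

I expected time to carry a flask along without moving the ratio; in alder it read 0.641 at 2.50 h and 0.623 at 4.00 h.

The forecast gave east > north-west > south > north-east > north, with 61% (53% to 65%) for the first flask and 10.2% (9% to 12%) for the last, on the ground that “target is about 0.63 of the substrate lost, independent of time and concentration”. Its ratio and mine come from the same readings, so their agreement checks nothing.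

East gave 56.6% and north 9.59%, in the order east > north-west > south > north-east > north, and the forecast held. Beside its target, east held 37.8% of isomer of the product at 6.00 h. In east the ratio came to 0.600, below my 0.620.

    substrate + reagent ⇌ target (K = 61.0 M⁻¹, k = 2.70 M⁻¹ h⁻¹)
    substrate + reagent ⇌ isomer of the product (K = 2400 M⁻¹, k = 1.40 M⁻¹ h⁻¹)
    target + free catalyst ⇌ isomer of the product + free catalyst, rate k3*[free catalyst]*[target] forward; the back reaction follows from the equilibrium constant (k = 1.50 M⁻¹ h⁻¹)
    2 free catalyst → spent catalyst A (k = 20.0 M⁻¹ h⁻¹)
    free catalyst → spent catalyst B (k = 0.0830 h⁻¹)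

East read at 15 h had 3.7% of its substrate left, so the ratio gave 59.7% target. That flask held 50.0%, below the ratio's figure, beside 46.3% of isomer of the product.

The runs come from a simulation for an exercise, and the scatter is random.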